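## Retrosynthetic overview

- The two aryl MOM ethers come off last. Before that, the furan ring (ring C) is closed by C–O bond formation: Sonogashira coupling of an arylalkyne (ring A) with 4-iodoresorcinol (ring B), then 5-endo-dig attack of the ortho phenol.
- The C6–O bond and the only stereocentre are made on the arylalkyne by a new enantioselective oxoammonium ene reaction at the terminal isopropylidene of a geranyl chain (key step).
- The geranyl chain is joined to ring A by allylation of an aryl copper reagent, made from 2-bromo-3,5-bis(methoxymethoxy)benzaldehyde, with geranyl bromide. The aldehyde then becomes the alkyne.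
- Ring order: rings A and B are bought (3,5-dihydroxybenzaldehyde, 4-iodoresorcinol). Ring C is the only ring formed, in the sixth of seven steps.

Assumption: the enantiomer of the oxoammonium reagent is taken to be the one that delivers the 6R alcohol. The sense of induction is untested; a trial on 2-methylhept-2-ene shows which enantiomer to use.

Reagent note: the oxoammonium salt is made outside the route (NOBF4 oxidation of the known enantiopure C2-symmetric nitroxide, MeCN, −40 °C) and is not counted as a step. Its amine is recovered after step 5.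

Convention: side-chain carbons are counted from the arene CH2 (C1) to the terminal CH2 (C8).

## Route

Step 1
Reactants: 1 3,5-dihydroxybenzaldehyde
Product: 2 3,5-bis(methoxymethoxy)benzaldehyde
Conditions: MOMCl (2.5 equiv), i-Pr2NEt, CH2Cl2, 0 → 25 °C
Reagents that add atoms: chloromethyl methyl ether, COCCl
Why: O-alkylation of both phenols by the reactive α-chloro ether under amine base (MOM acetal formation) leaves the aldehyde untouched.

Step 2
Reactants: 2 3,5-bis(methoxymethoxy)benzaldehyde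
Product: 3 2-bromo-3,5-bis(methoxymethoxy)benzaldehyde
Conditions: NBS (1.05 equiv), MeCN, 0 → 25 °C
Reagents that add atoms: N-bromosuccinimide, O=C1CCC(=O)N1Br
Why: Electrophilic aromatic bromination goes para to one ether and ortho to the other (C2), because the C4 site between the two ethers is more hindered, as is established for 3,5-dialkoxybenzaldehydes.

Step 3
Reactants: 3 2-bromo-3,5-bis(methoxymethoxy)benzaldehyde; 4 geranyl bromide [(2E)-1-bromo-3,7-dimethylocta-2,6-diene]
Product: 9 2-[(2E)-3,7-dimethylocta-2,6-dien-1-yl]-3,5-bis(methoxymethoxy)benzaldehyde, via lithium amino alkoxide 5 (not isolated), via aryllithium 6 (not isolated), via arylcopper 7 (not isolated), via geranylated amino alkoxide 8 (not isolated)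
Conditions: lithium 4-methylpiperazin-1-ide (N-methylpiperazine + n-BuLi), THF, −20 °C; n-BuLi, −78 °C; CuBr·SMe2, −78 → −40 °C; 4, −78 → 0 °C; aq NH4Cl
Reagents that add atoms: none
Why: In situ masking of the aldehyde as a lithium α-amino alkoxide (Comins-type protection) permits fast bromine–lithium exchange, transmetalation to the aryl copper species and SN2 allylation at the primary carbon of geranyl bromide with the E olefin retained, and aqueous work-up returns the aldehyde.

Step 4
Reactants: 9 2-[(2E)-3,7-dimethylocta-2,6-dien-1-yl]-3,5-bis(methoxymethoxy)benzaldehyde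
Product: 10 1-ethynyl-2-[(2E)-3,7-dimethylocta-2,6-dien-1-yl]-3,5-bis(methoxymethoxy)benzene
Conditions: dimethyl (1-diazo-2-oxopropyl)phosphonate, K2CO3, MeOH, 0 → 25 °C
Reagents that add atoms: dimethyl (1-diazo-2-oxopropyl)phosphonate, COP(=O)(OC)C(=[N+]=[N-])C(C)=O
Why: Seyferth–Gilbert homologation in the Ohira–Bestmann form turns the aldehyde into the terminal alkyne under mild basic conditions that leave the MOM ethers and both olefins alone.

Step 5
Reactants: 10 1-ethynyl-2-[(2E)-3,7-dimethylocta-2,6-dien-1-yl]-3,5-bis(methoxymethoxy)benzene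
Product: 12 (3R,6E)-8-[2-ethynyl-4,6-bis(methoxymethoxy)phenyl]-2,6-dimethylocta-1,6-dien-3-ol, via N-alkoxyamine 11 (not isolated)
Conditions: trans-2,5-dimethyl-1-oxo-2,5-diphenylpyrrolidin-1-ium tetrafluoroborate (1.05 equiv) of the enantiomeric series that gives (3R)-12, NaHCO3, MeCN/CH2Cl2, −40 °C; then Zn, AcOH/THF/H2O, 0 → 25 °C
Reagents that add atoms: trans-2,5-dimethyl-1-oxo-2,5-diphenylpyrrolidin-1-ium tetrafluoroborate, CC1(c2ccccc2)CCC(C)(c2ccccc2)[N+]1=O.F[B-](F)(F)F
Why: Proposed new method: an enantioselective oxoammonium ene reaction, in which the electrophilic oxygen of the C2-symmetric N-oxoammonium cation bonds to the less substituted carbon (C6) of the terminal trisubstituted olefin while a hydrogen of a C7 methyl group passes to nitrogen through a six-membered transition state, so that the C6–O bond, the 1,1-disubstituted olefin and the R stereocentre arise in one event; the phenyl and methyl flanks next to N=O differentiate the two olefin faces, the bulk of the reagent favours the open terminal olefin over the C2=C3 olefin shielded by the ortho,ortho-disubstituted arene, and Zn/AcOH then cleaves only the N–O bond; the closest known reactions are the racemic ene-like addition of achiral 2,2,6,6-tetramethylpiperidine-derived oxoammonium salts to trisubstituted alkenes (same regiochemistry) and the use of chiral oxoammonium ions in oxidative kinetic resolution of secondary alcohols.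

Step 6
Reactants: 12 (3R,6E)-8-[2-ethynyl-4,6-bis(methoxymethoxy)phenyl]-2,6-dimethylocta-1,6-dien-3-ol; 13 4-iodoresorcinol (4-iodobenzene-1,3-diol)
Product: 15 2-{2-[(2E,6R)-6-hydroxy-3,7-dimethylocta-2,7-dien-1-yl]-3,5-bis(methoxymethoxy)phenyl}-1-benzofuran-6-ol, via alkynylphenol 14 (not isolated)
Conditions: Pd(PPh3)2Cl2 (3 mol %), CuI (6 mol %), Et3N, DMF, 25 → 80 °C
Reagents that add atoms: none
Why: Sonogashira coupling at the aryl iodide is followed in the same pot by metal-assisted 5-endo-dig addition of the ortho phenol to the alkyne (C–O bond formation, heteroannulation), and since the para hydroxyl cannot cyclise the 6-hydroxybenzofuran regiochemistry is fixed by 13.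

Step 7
Reactants: 15 2-{2-[(2E,6R)-6-hydroxy-3,7-dimethylocta-2,7-dien-1-yl]-3,5-bis(methoxymethoxy)phenyl}-1-benzofuran-6-ol
Product: 16 2-{3,5-dihydroxy-2-[(2E,6R)-6-hydroxy-3,7-dimethylocta-2,7-dien-1-yl]phenyl}-1-benzofuran-6-ol (CNP0264263.1)
Conditions: p-toluenesulfonic acid monohydrate (1 equiv), MeOH, 25 °C
Reagents that add atoms: none
Why: Acid-catalysed acetal exchange with methanol removes both aryl MOM groups under conditions that are routinely tolerated by geranylated phenols and too mild to ionise the secondary allylic alcohol, so the stereocentre is untouched.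

## Compound list

1 | 3,5-dihydroxybenzaldehyde | O=Cc1cc(O)cc(O)c1 | starting material
2 | 3,5-bis(methoxymethoxy)benzaldehyde | O=Cc1cc(OCOC)cc(OCOC)c1 | intermediate
3 | 2-bromo-3,5-bis(methoxymethoxy)benzaldehyde | O=Cc1cc(OCOC)cc(OCOC)c1Br | intermediate
4 | geranyl bromide, (2E)-1-bromo-3,7-dimethylocta-2,6-diene | CC(C)=CCC/C(C)=C/CBr | starting material
5 | lithium [2-bromo-3,5-bis(methoxymethoxy)phenyl](4-methylpiperazin-1-yl)methanolate (racemic at the carbinol carbon) | CN1CCN(CC1)C(O[Li])c1cc(OCOC)cc(OCOC)c1Br | intermediate (not isolated)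
6 | lithium [2-lithio-3,5-bis(methoxymethoxy)phenyl](4-methylpiperazin-1-yl)methanolate | CN1CCN(CC1)C(O[Li])c1cc(OCOC)cc(OCOC)c1[Li] | intermediate (not isolated)
7 | lithium [2-cuprio-3,5-bis(methoxymethoxy)phenyl](4-methylpiperazin-1-yl)methanolate (aryl copper) | CN1CCN(CC1)C(O[Li])c1cc(OCOC)cc(OCOC)c1[Cu] | intermediate (not isolated)
8 | lithium {2-[(2E)-3,7-dimethylocta-2,6-dien-1-yl]-3,5-bis(methoxymethoxy)phenyl}(4-methylpiperazin-1-yl)methanolate | CC(C)=CCC/C(C)=C/Cc1c(OCOC)cc(OCOC)cc1C(O[Li])N1CCN(C)CC1 | intermediate (not isolated)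
9 | 2-[(2E)-3,7-dimethylocta-2,6-dien-1-yl]-3,5-bis(methoxymethoxy)benzaldehyde | CC(C)=CCC/C(C)=C/Cc1c(OCOC)cc(OCOC)cc1C=O | intermediate
10 | 1-ethynyl-2-[(2E)-3,7-dimethylocta-2,6-dien-1-yl]-3,5-bis(methoxymethoxy)benzene | CC(C)=CCC/C(C)=C/Cc1c(OCOC)cc(OCOC)cc1C#C | intermediate
11 | trans-1-{[(3R,6E)-8-[2-ethynyl-4,6-bis(methoxymethoxy)phenyl]-2,6-dimethylocta-1,6-dien-3-yl]oxy}-2,5-dimethyl-2,5-diphenylpyrrolidine (hand of the pyrrolidine not drawn here, in F8 or in the step 5 reagent) | CC1(c2ccccc2)CCC(C)(c2ccccc2)N1O[C@H](CC/C(C)=C/Cc1c(OCOC)cc(OCOC)cc1C#C)C(C)=C | intermediate (not isolated)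
12 | (3R,6E)-8-[2-ethynyl-4,6-bis(methoxymethoxy)phenyl]-2,6-dimethylocta-1,6-dien-3-ol | C=C(C)[C@H](O)CC/C(C)=C/Cc1c(OCOC)cc(OCOC)cc1C#C | intermediate
13 | 4-iodoresorcinol (4-iodobenzene-1,3-diol) | Oc1ccc(I)c(O)c1 | starting material
14 | 4-({2-[(2E,6R)-6-hydroxy-3,7-dimethylocta-2,7-dien-1-yl]-3,5-bis(methoxymethoxy)phenyl}ethynyl)benzene-1,3-diol | C=C(C)[C@H](O)CC/C(C)=C/Cc1c(OCOC)cc(OCOC)cc1C#Cc1ccc(O)cc1O | intermediate (not isolated)
15 | 2-{2-[(2E,6R)-6-hydroxy-3,7-dimethylocta-2,7-dien-1-yl]-3,5-bis(methoxymethoxy)phenyl}-1-benzofuran-6-ol | C=C(C)[C@H](O)CC/C(C)=C/Cc1c(OCOC)cc(OCOC)cc1-c1cc2ccc(O)cc2o1 | intermediate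
16 | 2-{3,5-dihydroxy-2-[(2E,6R)-6-hydroxy-3,7-dimethylocta-2,7-dien-1-yl]phenyl}-1-benzofuran-6-ol | C=C(C)[C@H](O)CC/C(C)=C/Cc1c(O)cc(O)cc1-c1cc2ccc(O)cc2o1 | target

## Step count and risks

Total step count: 7. Longest linear sequence: 7 steps (1 → 16); 4 and 13 enter as bought materials.

**Step 5 (the new oxoammonium ene reaction).** It can fail through low enantioselectivity, attack at the internal C2=C3 olefin, or hydride abstraction at the benzylic–allylic CH2. The fallback is known chemistry, sets out from 10 and comes back at 12. Shi epoxidation of 10 is run to partial conversion with the D-fructose-derived ketone 1,2:4,5-di-O-isopropylidene-β-D-erythro-hexo-2,3-diulo-2,6-pyranose (30 mol %), KHSO5 (as 2KHSO5·KHSO4·K2SO4), K2CO3 buffer at pH 10.5 and Bu4NHSO4 in MeCN/dimethoxymethane/H2O at 0 °C. This is selective for the more accessible terminal olefin and gives 1-ethynyl-3,5-bis(methoxymethoxy)-2-{(2E)-5-[(2R)-3,3-dimethyloxiran-2-yl]-3-methylpent-2-en-1-yl}benzene F1. Diethylaluminium 2,2,6,6-tetramethylpiperidide (4 equiv, one used up by the alkyne C–H) in toluene at 0 °C then removes a methyl proton and opens the C7–O bond. The C6–O bond and its configuration are untouched, and the product is 12.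

**Step 3 (one-pot masking, metalation and allylation).** It can fail through incomplete masking of the aldehyde, addition of n-BuLi to it, or allylation at the tertiary end of the geranyl unit. The fallback sets out from 3 and comes back at 9, and replaces the transient masking by an isolated acetal. HC(OMe)3 with catalytic pyridinium p-toluenesulfonate in MeOH at 25 °C gives 2-bromo-1-(dimethoxymethyl)-3,5-bis(methoxymethoxy)benzene F2. n-BuLi in THF at −78 °C gives [2-(dimethoxymethyl)-4,6-bis(methoxymethoxy)phenyl]lithium F3, and CuBr·SMe2 gives [2-(dimethoxymethyl)-4,6-bis(methoxymethoxy)phenyl]copper F4. Reaction with 4 gives 1-(dimethoxymethyl)-2-[(2E)-3,7-dimethylocta-2,6-dien-1-yl]-3,5-bis(methoxymethoxy)benzene F5. Pyridinium p-toluenesulfonate in acetone/H2O at 25 °C then frees aldehyde 9 without loss of the MOM ethers.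

**Step 7 (acidic removal of the MOM groups).** It can fail through addition of the freed ortho phenol to the C2=C3 olefin (chroman formation) or solvolysis of the allylic alcohol. The fallback sets out from 10 and comes back at 16. It takes the MOM groups off before the allylic alcohol exists and carries base-labile acetates instead.
- HCl (2 M in MeOH) at 40 °C converts 10 into 5-ethynyl-4-[(2E)-3,7-dimethylocta-2,6-dien-1-yl]benzene-1,3-diol F6.
- Ac2O in pyridine at 0 °C gives 5-ethynyl-4-[(2E)-3,7-dimethylocta-2,6-dien-1-yl]-1,3-phenylene diacetate F7.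
- The conditions of step 5 give, by way of trans-1-{[(3R,6E)-8-(2,4-diacetoxy-6-ethynylphenyl)-2,6-dimethylocta-1,6-dien-3-yl]oxy}-2,5-dimethyl-2,5-diphenylpyrrolidine F8 (not isolated), the alcohol 5-ethynyl-4-[(2E,6R)-6-hydroxy-3,7-dimethylocta-2,7-dien-1-yl]-1,3-phenylene diacetate F9.
- The conditions of step 6 with 13 at 60 °C give, by way of 4-[(2,4-dihydroxyphenyl)ethynyl]-5-... tolane 5-[(2,4-dihydroxyphenyl)ethynyl]-4-[(2E,6R)-6-hydroxy-3,7-dimethylocta-2,7-dien-1-yl]-1,3-phenylene diacetate F10 (not isolated), the benzofuran 5-(6-hydroxy-1-benzofuran-2-yl)-4-[(2E,6R)-6-hydroxy-3,7-dimethylocta-2,7-dien-1-yl]-1,3-phenylene diacetate F11.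
- K2CO3 in MeOH at 0 °C removes the acetates to give 16.

## Further compounds

F1 | step 5 | 1-ethynyl-3,5-bis(methoxymethoxy)-2-{(2E)-5-[(2R)-3,3-dimethyloxiran-2-yl]-3-methylpent-2-en-1-yl}benzene | CC1(C)O[C@@H]1CC/C(C)=C/Cc1c(OCOC)cc(OCOC)cc1C#C
F2 | step 3 | 2-bromo-1-(dimethoxymethyl)-3,5-bis(methoxymethoxy)benzene | COC(OC)c1cc(OCOC)cc(OCOC)c1Br
F3 | step 3 | [2-(dimethoxymethyl)-4,6-bis(methoxymethoxy)phenyl]lithium | COC(OC)c1cc(OCOC)cc(OCOC)c1[Li]
F4 | step 3 | [2-(dimethoxymethyl)-4,6-bis(methoxymethoxy)phenyl]copper | COC(OC)c1cc(OCOC)cc(OCOC)c1[Cu]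
F5 | step 3 | 1-(dimethoxymethyl)-2-[(2E)-3,7-dimethylocta-2,6-dien-1-yl]-3,5-bis(methoxymethoxy)benzene | CC(C)=CCC/C(C)=C/Cc1c(OCOC)cc(OCOC)cc1C(OC)OC
F6 | step 7 | 5-ethynyl-4-[(2E)-3,7-dimethylocta-2,6-dien-1-yl]benzene-1,3-diol | CC(C)=CCC/C(C)=C/Cc1c(O)cc(O)cc1C#C
F7 | step 7 | 5-ethynyl-4-[(2E)-3,7-dimethylocta-2,6-dien-1-yl]-1,3-phenylene diacetate | CC(C)=CCC/C(C)=C/Cc1c(OC(C)=O)cc(OC(C)=O)cc1C#C
F8 | step 7 | trans-1-{[(3R,6E)-8-(2,4-diacetoxy-6-ethynylphenyl)-2,6-dimethylocta-1,6-dien-3-yl]oxy}-2,5-dimethyl-2,5-diphenylpyrrolidine | CC1(c2ccccc2)CCC(C)(c2ccccc2)N1O[C@H](CC/C(C)=C/Cc1c(OC(C)=O)cc(OC(C)=O)cc1C#C)C(C)=C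
F9 | step 7 | 5-ethynyl-4-[(2E,6R)-6-hydroxy-3,7-dimethylocta-2,7-dien-1-yl]-1,3-phenylene diacetate | C=C(C)[C@H](O)CC/C(C)=C/Cc1c(OC(C)=O)cc(OC(C)=O)cc1C#C
F10 | step 7 | 5-[(2,4-dihydroxyphenyl)ethynyl]-4-[(2E,6R)-6-hydroxy-3,7-dimethylocta-2,7-dien-1-yl]-1,3-phenylene diacetate | C=C(C)[C@H](O)CC/C(C)=C/Cc1c(OC(C)=O)cc(OC(C)=O)cc1C#Cc1ccc(O)cc1O
F11 | step 7 | 5-(6-hydroxy-1-benzofuran-2-yl)-4-[(2E,6R)-6-hydroxy-3,7-dimethylocta-2,7-dien-1-yl]-1,3-phenylene diacetate | C=C(C)[C@H](O)CC/C(C)=C/Cc1c(OC(C)=O)cc(OC(C)=O)cc1-c1cc2ccc(O)cc2o1
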